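The constants are invented.

We begin with birch.

| setting | larch | birch | oak | elm |
|---|---|---|---|---|
| J | 0.15 M | 0.15 M | 0.15 M | 0.15 M |
| G | 0.150 M | 0.150 M | 0.150 M | 0.150 M |
| X | 2.5 mol% | 2.5 mol% | 2.5 mol% | 2.5 mol% |
| temperature | 80 °C | −10 °C | 50 °C | 20 °C |
| time | 50 s | 50 s | 50 s | 50 s |

    2 X → X2 (k1 = 7.8 L mol⁻¹ s⁻¹, Ea1 = 46.0 kJ mol⁻¹)
    J → E (k2 = 0.019 s⁻¹, Ea2 = 81.0 kJ mol⁻¹)
    J + X → X + Z (k3 = 12 L mol⁻¹ s⁻¹, Ea3 = 38.0 kJ mol⁻¹)
    J + Z → J.Z (k4 = 0.84 L mol⁻¹ s⁻¹, Ea4 = 63.0 kJ mol⁻¹)
    J + G → J.G (k5 = 0.31 L mol⁻¹ s⁻¹, Ea5 = 40.0 kJ mol⁻¹)
    (constants at 50 °C)

1. which flask leads in amount of Z, in percent of the J charged ("all alike" within 1.5 percentage points) (larch / birch / oak / elm / all alike)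
2. how much Z is there at the end, in percent of the J charged: larch
3. how much Z is there at the end, in percent of the J charged: birch
4. how much Z is there at the end, in percent of the J charged: oak
5. how much Z is there at the end, in percent of the J charged: elm

- percentages count the J that a species holds: one J.Z counts as two
- where a step has two of a species, its rate is k times that concentration squared, and two are used at each turn
- the list of constants is for 50 °C, to be carried to other temperatures by the activation energies

At the start of birch, J leaves by first-order channels, each carried from the reference temperature by its activation energy. With X at its charge of 0.00375 M, the catalytic step J + X → X + Z is a pseudo-first-order loss of J with constant κ = 0.00179 s⁻¹. With G at its charge, J + G → J.G gives γ = 0.00156 s⁻¹, and J → E gives δ = 1.97 × 10⁻⁵ s⁻¹. We carry one quantity, the Z share σ = κ/(κ + γ + δ) = 53.1%, the fraction of the departing J that becomes Z, a selectivity. Their sum is 0.00337 s⁻¹.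

There are two ways to the amount of Z in birch. In the first, J decays exponentially with that sum, so 15.5% of it goes in 50 s, and σ of this is 8.23%. In the second, we hold J at its charge and let X fall by second-order pairing, with first half-life h = 848 s. Mean X is then 0.972 of its charge, and κ times the time times this factor gives 8.69%. The second figure is higher, and both cheat: the first holds X at its charge, the second holds J. Mean J is 0.920 of its charge, so the correction for J is larger than the one for X, and the second way cheats more. Applying both corrections gives 8.00%, our figure for birch. J + Z → J.Z can wait in birch, since its drain on J stays small beside κ.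

In elm, κ = 0.0106 s⁻¹ and the channels, with X and G held at their charges, sum to 0.0216 s⁻¹. The share in elm is lower than in birch, 49.0%, but this sum reckons 66.0% of the J gone by the end. The product, 32.3%, counts no loss of Z or X, and we expect elm above birch. In oak, h is 17.1 s, shorter than the run, so a share reckoned with X at its charge does not last. We give no number for oak, nor for larch.

The forecast names elm and gives 8.4% for larch, 7.9% for birch, a little under our figure, 15.8% for oak and 23.2% for elm, saying of birch: “too slow, J is barely consumed, about 8%”.

The simulation puts elm in the lead with 23.1%, below our uncorrected count, ahead of oak at 15.8%, larch at 8.57% and birch at 7.91%. Birch's conversion of J at the end is 15.2%, and σ, a share reckoned for the start, times this conversion is 8.07%, which is 0.14 percentage points more than the Z in birch.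

Read at 12 s, the same birch flask should lose 3.96% of its J, and σ of that is 2.10% of Z. The simulation shows 2.08% of Z there, with 96% of the J left.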